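The oak run is slow: 0.096 M of product at 2.3 h on 0.0640 M of free catalyst means each catalyst takes 1.53 h per product made. We call this the turnover time.

| setting | oak | maple | larch | cedar |
|---|---|---|---|---|
| starting material | 0.800 M | 0.400 M | 0.800 M | 0.800 M |
| reagent | 0.880 M | 0.480 M | 1.30 M | 0.880 M |
| free catalyst | 0.0640 M | 0.0640 M | 0.0640 M | 0.320 M |
| time |  |  |  | 17 h |

| run | time / h | [product] / M |
|---|---|---|
| oak run | 0.76 | 0.024 |
| oak run | 2.3 | 0.096 |
| oak run | 4.4 | 0.166 |
| oak run | 6.9 | 0.231 |
| oak run | 9.9 | 0.270 |
| oak run | 13 | 0.292 |
| oak run | 17 | 0.304 |
| maple run | 0.76 | 0.015 |
| maple run | 2.3 | 0.047 |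
| maple run | 4.4 | 0.088 |
| maple run | 6.9 | 0.133 |
| maple run | 9.9 | 0.172 |
| maple run | 13 | 0.182 |
| maple run | 17 | 0.199 |
| larch run | 0.76 | 0.042 |
| larch run | 2.3 | 0.127 |
| larch run | 4.4 | 0.213 |
| larch run | 6.9 | 0.270 |
| larch run | 9.9 | 0.304 |
| larch run | 13 | 0.315 |
| larch run | 17 | 0.317 |

(standard deviation of a reading: 0.004 M)

- Overall: starting material + reagent -> product, with free catalyst as catalyst.
- Constant volume, constant temperature.
- An order is taken over about fifteen percent of the charge, up and down.

- reaction order in [reagent] at the outset, round the charge of the oak run, defined at two percent of the starting material turned into product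
- reaction order in [starting material] at the outset, round the charge of the oak run, defined at two percent of the starting material turned into product (one fixed amount of product, the same in the runs compared)
- product in the cedar run at 17 h, as a share of the starting material charged

Suppose the catalyst meets starting material and then reagent, and the two waits add. Two extreme flasks can then be solved in the head. If the meeting with starting material were the rate-limiting step, the order would be one in [starting material] and zero in [reagent]. If the meeting with reagent were, the orders would swap.

The larch run shows that oak lies between them. At equal [starting material], larch has 1.48 times oak's [reagent], yet its turnover time at the same hour is 1.16 h, so its speed rose by a factor of 1.32. That lies between no gain and the full factor.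

The reagent wait shrinks by the fraction 0.323 in larch while the other wait stays the same. Oak's turnover time fell by 0.370 h, so 0.756 is the reagent share, the fraction of oak's turnover time spent waiting for reagent. For a sum of two waits, this share is the order in [reagent], and the remainder, 0.244, is the order in [starting material]. The scatter of those two readings moves the share by about 0.122, so we commit to these orders as readings.

The forecast gives 0.85, 0.22 and 88%, judging that “the catalyst is close to saturation”. Our order in [reagent] stands lower than the forecast's.

The simulation gives 0.70, 0.33 and 79.6%.

    free catalyst + starting material → loaded catalyst + by-product (4.680 L mol⁻¹ h⁻¹)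
    loaded catalyst + reagent → product + free catalyst (1.181 L mol⁻¹ h⁻¹)
    free catalyst + product → spent catalyst + product (2.128 L mol⁻¹ h⁻¹)
    2 starting material → homo dimer (0.1033 L mol⁻¹ h⁻¹)

Our share of 0.756 lies 0.0560 from the order in [reagent], within its scatter. Carried to the maple run, it turns oak's simulated rate of 0.045 M h⁻¹ into 0.0239 M h⁻¹, against a simulated 0.023 M h⁻¹. In the cedar run, the path to spent catalyst and the path to homo dimer together hold product at 79.6%: without the first it reaches 88.8%, and without the second 86.3%.

The readings are calculated for substances that don't exist, noise included.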